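The plan rests on cutting the two bonds that attach the dimethylcyclohexane ring C to the cyclopentane ring B, C6–C7 and C12–C13 (numbering below). One three-component operation on an enantioenriched 4,6-dimethylcyclohexenone makes both: a vinylogous Mukaiyama–Michael addition of a 4-aryloxy dienol silane at C12, then acetal capture of the resulting enol silane at C7. It exploits the vicinal trans, all-equatorial C7/C12 pattern of ring C and the adjacent C11 methyl group, which relays configuration to C12, C7 and C13. The precursor is a simple monocyclic enone; aryl ether, dienophile and masked diene arrive with the partners, and an intramolecular Diels–Alder reaction later closes rings A and B.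

Key step: step 6

Numbering used throughout: C1=C2 is the vinyl group; ring A is C3, C4, C5, C6, C14, C15 (C4=C5); ring B is C6, C7, C12, C13, C14; ring C is C7 to C12 with methyl groups on C9 and C11; C13 bears the aryl ether oxygen; C16 is the ketone, C17 the lactam α-carbon, C18 the lactam carbonyl, C19 the lactam CH2, C20 the hemiaminal carbon, C21 the benzylic CH2.

Assumption: lithium (S,S)-bis(1-phenylethyl)amide is taken as the enantiomer of the base that gives the (R)-enol silane 2, by analogy with other 4-substituted cyclohexanones.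

Assumption: dienol silane 10 is used as the mixture of double-bond isomers formed; C6 in 13 to 15 and C17 in 23 to 27 are epimer mixtures that are removed or equilibrated later.

Step 1
Reactants: 1 4-methylcyclohexanone
Product: 2 (R)-trimethyl[(4-methylcyclohex-1-en-1-yl)oxy]silane
Conditions: (S,S)-bis(1-phenylethyl)amine, n-BuLi, THF, −78 °C; 1 and TMSCl (internal quench), −100 → −78 °C
Reagents that add atoms: chlorotrimethylsilane C[Si](C)(C)Cl
Why: Enantioselective deprotonation (desymmetrization) of the prochiral ketone by the C2-symmetric chiral lithium amide with in situ O-silylation should remove one of the two enantiotopic α-protons, so that the position of the enol double bond fixes C11 as the single reagent-controlled stereocentre of the route.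

Step 2
Reactants: 2 (R)-trimethyl[(4-methylcyclohex-1-en-1-yl)oxy]silane
Product: 4 (2R,4R)-2,4-dimethylcyclohexan-1-one (cis), via lithium enolate 3 (not isolated)
Conditions: MeLi, THF, 0 °C; MeI, −78 → 0 °C; NaOMe (cat.), MeOH, 25 °C
Reagents that add atoms: iodomethane CI
Why: Regiospecific enolate generation from the enol silane and enolate C-alkylation should place the methyl group on the marked α-carbon (C9), and methoxide equilibration of this epimerisable centre should give the cis-diequatorial ketone.

Step 3
Reactants: 4 (2R,4R)-2,4-dimethylcyclohexan-1-one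
Product: 6 (4S,6R)-4,6-dimethylcyclohex-2-en-1-one, via kinetic enol silane 5 (not isolated)
Conditions: LiN(iPr)2, TMSCl, THF, −78 °C; then Pd(OAc)2 (1.0 equiv), MeCN, 25 °C
Reagents that add atoms: none
Why: Kinetic deprotonation at the less substituted α-CH2 followed by Saegusa–Ito oxidation of the enol silane with divalent palladium should place the enone double bond at C7=C12, away from the α-methyl group, without touching either stereocentre.

Step 4
Reactants: 7 4-(methoxymethyl)phenol; 8 methyl (E)-4-bromobut-2-enoate
Product: 9 methyl (E)-4-[4-(methoxymethyl)phenoxy]but-2-enoate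
Conditions: K2CO3, acetone, 56 °C
Reagents that add atoms: none
Why: Williamson ether synthesis, in which the phenoxide displaces the primary allylic bromide by SN2, should give the aryl ether that later becomes the C13–O bond.

Step 5
Reactants: 9 methyl (E)-4-[4-(methoxymethyl)phenoxy]but-2-enoate
Product: 10 {[1-methoxy-4-[4-(methoxymethyl)phenoxy]buta-1,3-dien-1-yl]oxy}trimethylsilane (isomer mixture)
Conditions: LiN(iPr)2, THF–DMPU, −78 °C; TMSCl
Reagents that add atoms: chlorotrimethylsilane C[Si](C)(C)Cl
Why: γ-Deprotonation of the enoate and O-silylation of the dienolate (vinylogous silyl ketene acetal formation) should give the dienol silane whose terminal carbon is the nucleophilic site because it carries the oxygen donor.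

Step 6
Reactants: 6 (4S,6R)-4,6-dimethylcyclohex-2-en-1-one; 10 dienol silane; 11 1,1,3,3-tetramethoxypropane
Product: 13 methyl (E)-4-[4,6-dimethyl-3-oxo-2-(1,3,3-trimethoxypropyl)cyclohexyl]-4-[4-(methoxymethyl)phenoxy]but-2-enoate (C7/C9/C11/C12/C13 as in 28; C6 epimers), via ring C enol silane 12 (not isolated)
Conditions: TMSOTf (10 mol %), CH2Cl2, −78 °C; after consumption of 10: 11 (3 equiv), TMSOTf (10 mol %), −78 → −30 °C; NaHCO3 (aq)
Reagents that add atoms: none
Why: TMSOTf silylates the enone oxygen, the γ-carbon of 10 adds to C12 (vinylogous Mukaiyama–Michael addition) and silyl transfer leaves ring C as the C7=C8 enol silane 12, which is then captured at C7 by the oxocarbenium ion generated from 11 (Mukaiyama-type aldol reaction with an acetal). The closest known reactions are vinylogous Mukaiyama–Michael additions of 2-silyloxyfurans and crotonate-derived dienol silanes to cyclic enones and one-pot Michael–aldol three-component couplings of enol silanes. No ring is closed; three components are joined and the bonds C12–C13 and C6–C7 are formed. C12 is set by attack anti to the adjacent C11 methyl group of the 4-substituted cyclohexenone, C7 by attack anti to the new C12 side chain so that both substituents become equatorial and trans, and C13 by an open antiperiplanar transition state in which the aryloxy group points away from ring C, which should favour the C13 configuration of the target; C6 forms as a mixture and is removed in step 8. The step needs γ- over α-attack of the dienolate (secured by the terminal oxygen donor), 1,4- over 1,2-addition (secured by silyl triflate activation at low temperature) and diastereocontrol at C13, which is its least secure element.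

Step 7
Reactants: 13 three-component adduct
Product: 15 methyl (E)-4-[4,6-dimethyl-2-(1,3,3-trimethoxypropyl)cyclohexyl]-4-[4-(methoxymethyl)phenoxy]but-2-enoate, via tosylhydrazone 14 (not isolated)
Conditions: TsNHNH2, MeOH, 50 °C; then catecholborane, CHCl3, 0 °C; NaOAc·3H2O, 60 °C
Reagents that add atoms: none
Why: Reductive deoxygenation of the ketone through its tosylhydrazone (hydride addition to C=N, then acetate-induced loss of sulfinate and N2 from the diazene) should turn C8=O into CH2 under conditions that spare the enoate, the acetal and the aryl ethers, while C7 and C9 already hold their equatorial, thermodynamically preferred configuration.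

Step 8
Reactants: 15 deoxygenated acetal
Product: 16 methyl (E)-4-[4,6-dimethyl-2-[(E)-3-oxoprop-1-en-1-yl]cyclohexyl]-4-[4-(methoxymethyl)phenoxy]but-2-enoate
Conditions: TsOH·H2O (cat.), acetone–H2O, 40 °C
Reagents that add atoms: water O
Why: Acid hydrolysis of the dimethyl acetal and acid-catalysed β-elimination of methanol from the β-methoxy aldehyde should give the conjugated (E)-enal, the thermodynamically preferred geometry, and remove the uncontrolled C6 stereocentre.

Step 9
Reactants: 16 (E)-enal
Product: 18 methyl (E)-4-[2-[(1E,3Z)-hexa-1,3,5-trien-1-yl]-4,6-dimethylcyclohexyl]-4-[4-(methoxymethyl)phenoxy]but-2-enoate, via β-oxido phosphine 17 (not isolated)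
Conditions: allyldiphenylphosphine, t-BuLi, THF, −78 °C; Ti(OiPr)4; 16, −78 → 0 °C; MeI, 25 °C
Reagents that add atoms: allyldiphenylphosphine C=CCP(c1ccccc1)c1ccccc1
Why: The α-phosphinoallyl titanium reagent should add to the aldehyde, in preference to the enoate, to give the erythro β-oxido phosphine, and P-methylation triggers a syn-elimination of the phosphine oxide (Wittig-type olefination) that should give the (Z)-configured C3=C4 bond of the terminal diene.

Step 10
Reactants: 18 (1E,3Z)-triene enoate
Product: 19 tricyclic methyl ester (rings A/B/C closed; C3 vinyl; C13 aryl ether; C15 CO2Me; all stereocentres as in 28)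
Conditions: Et2AlCl (1.5 equiv), CH2Cl2, −78 → 25 °C; potassium sodium tartrate (aq)
Reagents that add atoms: none
Why: The Lewis-acid-promoted intramolecular Diels–Alder reaction through the ester-endo, tether-anti transition state should close rings A and B trans-fused, the (E)-dienophile giving the trans C14/C15 pair, the inside (Z) vinyl group ending trans to C7 at C3, and the diene face being chosen by C7, C12 and C13 so that ring A lies anti to ring C and C15 trans to the aryloxy group.

Step 11
Reactants: 19 tricyclic methyl ester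
Product: 20 tricyclic β-keto ester (C15–C(=O)–CH2–CO2Me)
Conditions: MeOAc, LiN(iPr)2, THF, −78 °C; then 19, −78 → −20 °C; AcOH
Reagents that add atoms: methyl acetate COC(C)=O
Why: Crossed Claisen condensation with excess lithium enolate of methyl acetate, driven by deprotonation of the β-keto ester formed, should add C17 and C18, while C15 keeps its more stable configuration trans to both ring neighbours.

Step 12
Reactants: 20 tricyclic β-keto ester
Product: 21 tricyclic β-keto ester aryl aldehyde (C21 as CHO)
Conditions: DDQ, CH2Cl2–pH 7 buffer, 0 → 25 °C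
Reagents that add atoms: water O
Why: Benzylic oxidation of the p-alkoxybenzyl methyl ether by DDQ (hydride abstraction to the oxocarbenium ion, as in the oxidative cleavage of p-methoxybenzyl ethers) and hydrolysis of the hemiacetal should give the benzaldehyde.

Step 13
Reactants: 21 β-keto ester aryl aldehyde; 22 vinyltriphenylphosphonium bromide
Product: 24 macrocyclic (Z)-alkene β-keto ester (13-membered cyclophane; C20=C21), via phosphonium enolate 23 (not isolated)
Conditions: KN(SiMe3)2 (1.0 equiv), THF–DMF, −78 °C; 22, → 25 °C; dilution to 1 mM; KN(SiMe3)2 (1.1 equiv), −78 → 25 °C; NH4Cl (aq)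
Reagents that add atoms: none
Why: Michael addition of the β-keto ester enolate to the vinylphosphonium salt gives the phosphonium enolate, and the second equivalent of base forms the non-stabilised ylide for an intramolecular salt-free Wittig reaction with the aryl aldehyde, which under high dilution should close the 13-membered ring as the (Z)-alkene, the only geometry the cyclophane can hold.

Step 14
Reactants: 24 macrocyclic (Z)-alkene β-keto ester
Product: 26 macrocyclic 1,4-diketo ester (C20 ketone; C21 benzylic CH2), via epoxide 25 (not isolated)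
Conditions: dimethyldioxirane (1.05 equiv), acetone, −40 °C; then Sc(OTf)3 (5 mol %), CH2Cl2, −20 °C
Reagents that add atoms: dimethyldioxirane CC1(C)OO1
Why: Epoxidation should occur at the strained, electron-rich (Z)-styrene alkene in preference to the ring A alkene and the vinyl group, and the Lewis-acid-catalysed Meinwald rearrangement through the p-alkoxybenzyl cation at C21 with 1,2-hydride shift should give the C20 ketone.

Step 15
Reactants: 26 macrocyclic 1,4-diketo ester
Product: 28 target CNP0539220.2, via keto amide 27 (not isolated)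
Conditions: NH3, MeOH–H2O, sealed tube, 100 °C
Reagents that add atoms: ammonia N
Why: Aminolysis of the methyl ester gives the primary amide, whose nitrogen adds to the C20 ketone (5-exo-trig) to form the γ-lactam hemiaminal, and C17 (epimerisable β-dicarbonyl centre) and C20 (reversible hemiaminal) should settle under thermodynamic control in the configuration that the strained cyclophane enforces.

Compound list

1 | 4-methylcyclohexanone | CC1CCC(=O)CC1 | starting material
2 | (R)-trimethyl[(4-methylcyclohex-1-en-1-yl)oxy]silane | C[Si](C)(C)OC1=CC[C@H](C)CC1 | intermediate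
3 | lithium (R)-4-methylcyclohex-1-en-1-olate | [Li+].[O-]C1=CC[C@H](C)CC1 | intermediate
4 | (2R,4R)-2,4-dimethylcyclohexan-1-one (cis) | O=C1[C@H](C)C[C@H](C)CC1 | intermediate
5 | trimethylsilyl enol ether of 4 on the CH2 side (cis-4,6-dimethylcyclohex-1-enyl silyl ether, stereocentres as in 4) | C[Si](C)(C)OC1=CC[C@@H](C)C[C@H]1C | intermediate
6 | (4S,6R)-4,6-dimethylcyclohex-2-en-1-one (cis) | O=C1C=C[C@@H](C)C[C@H]1C | intermediate
7 | 4-(methoxymethyl)phenol | COCc1ccc(O)cc1 | starting material
8 | methyl (E)-4-bromobut-2-enoate | COC(=O)/C=C/CBr | starting material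
9 | methyl (E)-4-[4-(methoxymethyl)phenoxy]but-2-enoate | COC(=O)/C=C/COc1ccc(COC)cc1 | intermediate
10 | {[1-methoxy-4-[4-(methoxymethyl)phenoxy]buta-1,3-dien-1-yl]oxy}trimethylsilane, mixture of double-bond isomers | COC(O[Si](C)(C)C)=CC=COc1ccc(COC)cc1 | intermediate
11 | 1,1,3,3-tetramethoxypropane | COC(OC)CC(OC)OC | starting material
12 | methyl (E)-4-[4,6-dimethyl-3-(trimethylsilyloxy)cyclohex-2-en-1-yl]-4-[4-(methoxymethyl)phenoxy]but-2-enoate; C9, C11, C12, C13 as in 28 | C1=C(O[Si](C)(C)C)[C@H](C)C[C@H](C)[C@H]1[C@@H](Oc1ccc(COC)cc1)/C=C/C(=O)OC | intermediate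
13 | methyl (E)-4-[4,6-dimethyl-3-oxo-2-(1,3,3-trimethoxypropyl)cyclohexyl]-4-[4-(methoxymethyl)phenoxy]but-2-enoate; C7, C9, C11, C12, C13 as in 28, C6 epimer mixture | COC(OC)CC(OC)[C@@H]1C(=O)[C@H](C)C[C@H](C)[C@H]1[C@@H](Oc1ccc(COC)cc1)/C=C/C(=O)OC | intermediate
14 | C8 tosylhydrazone of 13 | COC(OC)CC(OC)[C@@H]1C(=NNS(=O)(=O)c2ccc(C)cc2)[C@H](C)C[C@H](C)[C@H]1[C@@H](Oc1ccc(COC)cc1)/C=C/C(=O)OC | intermediate
15 | methyl (E)-4-[4,6-dimethyl-2-(1,3,3-trimethoxypropyl)cyclohexyl]-4-[4-(methoxymethyl)phenoxy]but-2-enoate; C7, C9, C11, C12, C13 as in 28, C6 epimer mixture | COC(OC)CC(OC)[C@@H]1C[C@H](C)C[C@H](C)[C@H]1[C@@H](Oc1ccc(COC)cc1)/C=C/C(=O)OC | intermediate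
16 | methyl (E)-4-[4,6-dimethyl-2-[(E)-3-oxoprop-1-en-1-yl]cyclohexyl]-4-[4-(methoxymethyl)phenoxy]but-2-enoate; stereocentres as in 28 | O=C/C=C/[C@@H]1C[C@H](C)C[C@H](C)[C@H]1[C@@H](Oc1ccc(COC)cc1)/C=C/C(=O)OC | intermediate
17 | erythro β-hydroxy phosphine adduct of 16 (C4 hydroxy, C3 diphenylphosphanyl, present as its titanium alkoxide; two erythro isomers) | C=CC(P(c1ccccc1)c1ccccc1)C(O)/C=C/[C@@H]1C[C@H](C)C[C@H](C)[C@H]1[C@@H](Oc1ccc(COC)cc1)/C=C/C(=O)OC | intermediate
18 | methyl (E)-4-[2-[(1E,3Z)-hexa-1,3,5-trien-1-yl]-4,6-dimethylcyclohexyl]-4-[4-(methoxymethyl)phenoxy]but-2-enoate; stereocentres as in 28 | C=C/C=C\C=C\[C@@H]1C[C@H](C)C[C@H](C)[C@H]1[C@@H](Oc1ccc(COC)cc1)/C=C/C(=O)OC | intermediate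
19 | tricyclic methyl ester: rings A, B and C of 28 with C3 vinyl, C13 4-(methoxymethyl)phenoxy and C15 CO2Me; all stereocentres as in 28 | C=C[C@@H]1C=C[C@H]2[C@@H]3C[C@H](C)C[C@H](C)[C@H]3[C@@H](Oc3ccc(COC)cc3)[C@@H]2[C@H]1C(=O)OC | intermediate
20 | tricyclic β-keto ester: as 19 with C15–C(=O)–CH2–CO2Me | C=C[C@@H]1C=C[C@H]2[C@@H]3C[C@H](C)C[C@H](C)[C@H]3[C@@H](Oc3ccc(COC)cc3)[C@@H]2[C@H]1C(=O)CC(=O)OC | intermediate
21 | tricyclic β-keto ester with 4-formylphenoxy group on C13 | C=C[C@@H]1C=C[C@H]2[C@@H]3C[C@H](C)C[C@H](C)[C@H]3[C@@H](Oc3ccc(C=O)cc3)[C@@H]2[C@H]1C(=O)CC(=O)OC | intermediate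
22 | vinyltriphenylphosphonium bromide | [Br-].C=C[P+](c1ccccc1)(c1ccccc1)c1ccccc1 | starting material
23 | phosphonium enolate (zwitterion) from 21 and 22: C17 carbanion, C19–C20 chain ending in PPh3+ | C=C[C@@H]1C=C[C@H]2[C@@H]3C[C@H](C)C[C@H](C)[C@H]3[C@@H](Oc3ccc(C=O)cc3)[C@@H]2[C@H]1C(=O)[C-](C(=O)OC)CC[P+](c1ccccc1)(c1ccccc1)c1ccccc1 | intermediate
24 | macrocyclic (Z)-C20=C21 alkene β-keto methyl ester (13-membered cyclophane); core as in 28, C17 epimers | C=C[C@@H]1C=C[C@H]2[C@@H]3C[C@H](C)C[C@H](C)[C@H]3[C@H]3Oc4ccc(cc4)/C=C\CC(C(=O)OC)C(=O)[C@@H]1[C@H]23 | intermediate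
25 | cis-C20–C21 epoxide of 24 | C=C[C@@H]1C=C[C@H]2[C@@H]3C[C@H](C)C[C@H](C)[C@H]3[C@H]3Oc4ccc(cc4)C4OC4CC(C(=O)OC)C(=O)[C@@H]1[C@H]23 | intermediate
26 | macrocyclic 1,4-diketo methyl ester (C16 and C20 ketones, C17 CO2Me); core as in 28, C17 epimers | C=C[C@@H]1C=C[C@H]2[C@@H]3C[C@H](C)C[C@H](C)[C@H]3[C@H]3Oc4ccc(cc4)CC(=O)CC(C(=O)OC)C(=O)[C@@H]1[C@H]23 | intermediate
27 | macrocyclic 1,4-diketo primary amide | C=C[C@@H]1C=C[C@H]2[C@@H]3C[C@H](C)C[C@H](C)[C@H]3[C@H]3Oc4ccc(cc4)CC(=O)CC(C(N)=O)C(=O)[C@@H]1[C@H]23 | intermediate
28 | CNP0539220.2, (3R,6S,7S,9R,11S,12R,13R,14S,15S,17S,20S) in the numbering above | C=C[C@@H]1C=C[C@H]2[C@@H]3C[C@H](C)C[C@H](C)[C@H]3[C@H]3Oc4ccc(cc4)C[C@@]4(O)C[C@H](C(=O)N4)C(=O)[C@@H]1[C@H]23 | target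

Total step count: 15. Longest linear sequence: 13 steps (steps 1 to 3 and 6 to 15).

Steps most likely to fail

Step 6. The open transition state may discriminate poorly between the two faces of the dienolate terminus, so that C13 forms as an epimer mixture, or the dienolate may attack through its α-carbon. The fallback sets out from 6 (with 11) and returns at 13; it fixes C13 by reagent control. Methyl (E)-4-[(tert-butyldimethylsilyl)oxy]but-2-enoate F1, made from methyl (E)-4-hydroxybut-2-enoate with TBSCl and imidazole, is converted as in step 5 into the dienol silane F2. The protocol of step 6 then gives the C13 silyl ether F3 as an epimer mixture, and HF·pyridine gives the alcohols F4. Oxidation with 1,1,1-triacetoxy-1,1-dihydro-1,2-benziodoxol-3(1H)-one gives the γ-keto enoate F5, in which both epimers converge. Corey–Bakshi–Shibata reduction of this activated ketone, which should react ahead of the hindered ring ketone, with the catalyst enantiomer that delivers the (13R) alcohol F6 sets C13. Mitsunobu etherification with phenol 7 (PPh3, diisopropyl azodicarboxylate) inverts C13 and gives 13.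

Step 10. The diene must hold the (Z)-vinyl group inside in its s-cis form, so the cycloaddition may be slow and leave time for polymerisation of the triene, double-bond isomerisation or 6π-electrocyclisation. The fallback sets out from 16 and returns at 19; it replaces the inside vinyl group by a linear alkynyl group. Peterson olefination of 16 with lithiated 1,3-bis(triisopropylsilyl)propyne should give the (Z)-enyne F7, which is small in the inside position and cannot electrocyclise. Et2AlCl then gives the alkynyl tricycle F8 by the same intramolecular Diels–Alder reaction. Bu4NF gives the terminal alkyne F9, and semihydrogenation (H2, Pd/CaCO3 poisoned with Pb(OAc)2, quinoline) gives 19.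

Step 13. The 13-membered cyclophane is strained, so the ylide may react between molecules and give oligomers in place of the ring. The fallback sets out from 21 and returns at 26, and it also bypasses step 14. Michael addition of 21 to nitroethylene (released from 2-nitroethyl acetate with Et3N) gives the nitro aldehyde F10. An intramolecular Henry condensation (NH4OAc, AcOH, 80 °C, high dilution) closes the ring as the (E)-nitroalkene F11, in which the aryl group and the ring CH2 are cis. Fe powder in AcOH–H2O reduces F11 to the enamine/imine, whose hydrolysis gives 26.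

Further compounds

F1 | step 6 | methyl (E)-4-[(tert-butyldimethylsilyl)oxy]but-2-enoate | COC(=O)/C=C/CO[Si](C)(C)C(C)(C)C
F2 | step 6 | tert-butyl{[4-methoxy-4-(trimethylsilyloxy)buta-1,3-dien-1-yl]oxy}dimethylsilane (isomer mixture) | COC(O[Si](C)(C)C)=CC=CO[Si](C)(C)C(C)(C)C
F3 | step 6 | analogue of 13 with C13 tert-butyldimethylsilyl ether (C13 and C6 epimers) | COC(OC)CC(OC)[C@@H]1C(=O)[C@H](C)C[C@H](C)[C@H]1C(O[Si](C)(C)C(C)(C)C)/C=C/C(=O)OC
F4 | step 6 | analogue of 13 with free C13 hydroxyl (C13 and C6 epimers) | COC(OC)CC(OC)[C@@H]1C(=O)[C@H](C)C[C@H](C)[C@H]1C(O)/C=C/C(=O)OC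
F5 | step 6 | analogue of 13 with C13 ketone (γ-keto enoate; C6 epimers) | COC(OC)CC(OC)[C@@H]1C(=O)[C@H](C)C[C@H](C)[C@H]1C(=O)/C=C/C(=O)OC
F6 | step 6 | (13R) alcohol, the C13 epimer needed for Mitsunobu inversion to 13 | COC(OC)CC(OC)[C@@H]1C(=O)[C@H](C)C[C@H](C)[C@H]1[C@H](O)/C=C/C(=O)OC
F7 | step 10 | (1E,3Z)-dienyne analogue of 18 with triisopropylsilylethynyl in place of vinyl | CC(C)[Si](C(C)C)(C(C)C)C#C/C=C\C=C\[C@@H]1C[C@H](C)C[C@H](C)[C@H]1[C@@H](Oc1ccc(COC)cc1)/C=C/C(=O)OC
F8 | step 10 | analogue of 19 with C3 triisopropylsilylethynyl group | CC(C)[Si](C(C)C)(C(C)C)C#C[C@@H]1C=C[C@H]2[C@@H]3C[C@H](C)C[C@H](C)[C@H]3[C@@H](Oc3ccc(COC)cc3)[C@@H]2[C@H]1C(=O)OC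
F9 | step 10 | analogue of 19 with C3 ethynyl group | C#C[C@@H]1C=C[C@H]2[C@@H]3C[C@H](C)C[C@H](C)[C@H]3[C@@H](Oc3ccc(COC)cc3)[C@@H]2[C@H]1C(=O)OC
F10 | step 13 | nitro aldehyde: 21 carrying a 2-nitroethyl group on C17 (C17 epimers) | C=C[C@@H]1C=C[C@H]2[C@@H]3C[C@H](C)C[C@H](C)[C@H]3[C@@H](Oc3ccc(C=O)cc3)[C@@H]2[C@H]1C(=O)C(CC[N+](=O)[O-])C(=O)OC
F11 | step 13 | macrocyclic (E)-nitroalkene (C20 nitro, C20=C21; C17 epimers) | C=C[C@@H]1C=C[C@H]2[C@@H]3C[C@H](C)C[C@H](C)[C@H]3[C@H]3Oc4ccc(cc4)/C=C(/[N+](=O)[O-])CC(C(=O)OC)C(=O)[C@@H]1[C@H]23
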